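**Retrosynthetic overview**

1. Target 13 ⇐ 1,2-reduction of the C5 carbonyl of epoxyquinone 12 from the face anti to the oxirane (sets C5), after ω-hydroxylation of the terminal (E)-methyl group.
2. Epoxyquinone ⇐ direct catalytic asymmetric nucleophilic epoxidation of the free, unmasked 2,5-disubstituted farnesyl benzoquinone 8; this forms the oxirane and both of its stereocentres in one step.
3. Quinone 8 ⇐ oxidative demethylation of a 1,4-dimethoxyarene, built from 1,4-dibromo-2,5-dimethoxybenzene by two successive Br/Li exchanges (farnesyl bromide, then formaldehyde).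
4. Ring order: the six-membered carbocycle is bought as the arene and oxidised to the quinone; the oxirane is the only ring formed (step 4). This mirrors hydroquinone → quinone → epoxyquinone → ketoreduction → ω-hydroxylation.

**Assumption:** the cinchona salt in step 4 is used as the pseudoenantiomer that delivers the (1R,6S) oxirane, the conditions being the same for either.

**Conventions:** "farnesyl" = (2E,6E)-3,7,11-trimethyldodeca-2,6,10-trien-1-yl. Bicyclic compounds are numbered C1 = farnesyl-bearing oxirane carbon, C2 = C=O next to it, C3 = CH=, C4 = carbon bearing the CH2O group, C5, C6 = oxirane CH, O7.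

**Step 1**
Reactants: 1 1,4-dibromo-2,5-dimethoxybenzene; 2 (2E,6E)-farnesyl bromide
Product: 4 1-bromo-4-[(2E,6E)-farnesyl]-2,5-dimethoxybenzene, via aryllithium 3 (not isolated)
Conditions: n-BuLi (1.0 equiv), THF, −78 °C; then CuBr·SMe2 (10 mol %), 2, −78 °C to rt
Reagents that add atoms: none
Why: Mono bromine–lithium exchange with one equivalent of n-BuLi, then copper-catalysed SN2 allylation of the aryllithium by the primary allylic bromide, gives the linear farnesyl arene with the olefin geometry of 2 retained and no stereocentre formed.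

**Step 2**
Reactants: 4 1-bromo-4-[(2E,6E)-farnesyl]-2,5-dimethoxybenzene
Product: 7 tert-butyl({4-[(2E,6E)-farnesyl]-2,5-dimethoxyphenyl}methoxy)diphenylsilane, via aryllithium 5 (not isolated), via lithium alkoxide 6 (not isolated)
Conditions: n-BuLi (1.1 equiv), THF, −78 °C; HCHO (g), −78 to 0 °C; then t-BuPh2SiCl, DMAP (cat.), rt
Reagents that add atoms: formaldehyde (C=O); tert-butyl(chloro)diphenylsilane (CC(C)(C)[Si](Cl)(c1ccccc1)c1ccccc1)
Why: A second bromine–lithium exchange, 1,2-addition of the aryllithium to monomeric formaldehyde and in situ O-silylation of the lithium alkoxide install the last ring carbon as a bulky, base-stable silyl ether that is not a leaving group.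

**Step 3**
Reactants: 7 tert-butyl({4-[(2E,6E)-farnesyl]-2,5-dimethoxyphenyl}methoxy)diphenylsilane
Product: 8 2-{[(tert-butyldiphenylsilyl)oxy]methyl}-5-[(2E,6E)-farnesyl]cyclohexa-2,5-diene-1,4-dione
Conditions: (NH4)2Ce(NO3)6 (2.5 equiv), MeCN/H2O (2:1), 0 °C, 15 min
Reagents that add atoms: water (O)
Why: Oxidative demethylation of the 1,4-dimethoxyarene by tetravalent cerium (two one-electron oxidations with water attacking the ipso carbons) gives the p-quinone faster than the isolated trisubstituted olefins or the silyl ether react.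

**Step 4**
Reactants: 8 2-{[(tert-butyldiphenylsilyl)oxy]methyl}-5-[(2E,6E)-farnesyl]cyclohexa-2,5-diene-1,4-dione
Product: 9 (1R,6S)-4-{[(tert-butyldiphenylsilyl)oxy]methyl}-1-[(2E,6E)-farnesyl]-7-oxabicyclo[4.1.0]hept-3-ene-2,5-dione
Conditions: t-BuOOH (1.2 equiv), N-(9-anthracenylmethyl)cinchonidinium or N-(9-anthracenylmethyl)cinchoninium chloride (10 mol %, pseudoenantiomer chosen for the 1R,6S configuration), 0.1 M aq NaOH (0.3 equiv), toluene, 0 °C
Reagents that add atoms: tert-butyl hydroperoxide (CC(C)(C)OO)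
Why: Proposed new method: Weitz–Scheffer epoxidation under chiral ion-pair control, the closest known reaction being the cinchona-ammonium-catalysed epoxidation of 2-alkyl-1,4-naphthoquinones; t-BuOO− is expected to add to the CH of the farnesyl-bearing double bond because the other CH is shielded on both faces by the neighbouring CH2OSi(t-Bu)Ph2 group, the resulting enolate closes on the peroxide oxygen, and the chiral cation selects the quinone face so that both oxirane stereocentres (1R,6S) are set together.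

**Step 5**
Reactants: 9 (1R,6S)-4-{[(tert-butyldiphenylsilyl)oxy]methyl}-1-[(2E,6E)-farnesyl]-7-oxabicyclo[4.1.0]hept-3-ene-2,5-dione
Product: 11 (1R,6S)-4-(acetoxymethyl)-1-[(2E,6E)-farnesyl]-7-oxabicyclo[4.1.0]hept-3-ene-2,5-dione, via hydroxymethyl epoxyquinone 10 (not isolated)
Conditions: HF·pyridine, pyridine, THF, 0 °C to rt; then Ac2O, 0 °C
Reagents that add atoms: acetic anhydride (CC(=O)OC(C)=O)
Why: Fluoride-mediated desilylation followed by esterification in the same flask acetylates the only hydroxyl present at this stage, so no selectivity problem arises and the oxirane stereocentres are untouched.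

**Step 6**
Reactants: 11 (1R,6S)-4-(acetoxymethyl)-1-[(2E,6E)-farnesyl]-7-oxabicyclo[4.1.0]hept-3-ene-2,5-dione
Product: 12 (1R,6S)-4-(acetoxymethyl)-1-[(2E,6E,10E)-12-hydroxy-3,7,11-trimethyldodeca-2,6,10-trien-1-yl]-7-oxabicyclo[4.1.0]hept-3-ene-2,5-dione
Conditions: SeO2 (0.3 equiv), t-BuOOH (2 equiv), salicylic acid (10 mol %), CH2Cl2, 0 °C to rt; stop at partial conversion and recycle 11
Reagents that add atoms: selenium dioxide (O=[Se]=O), which transfers the oxygen; tert-butyl hydroperoxide (CC(C)(C)OO), the terminal oxidant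
Why: SeO2-catalysed allylic oxidation (ene reaction then [2,3]-sigmatropic shift) attacks the most electron-rich and least hindered terminal trisubstituted olefin and gives the (E)-allylic alcohol at the methyl trans to the chain, the olefin nearest the ring being deactivated by the epoxy ketone.

**Step 7**
Reactants: 12 (1R,6S)-4-(acetoxymethyl)-1-[(2E,6E,10E)-12-hydroxy-3,7,11-trimethyldodeca-2,6,10-trien-1-yl]-7-oxabicyclo[4.1.0]hept-3-ene-2,5-dione
Product: 13 (1R,5R,6R)-4-(acetoxymethyl)-5-hydroxy-1-[(2E,6E,10E)-12-hydroxy-3,7,11-trimethyldodeca-2,6,10-trien-1-yl]-7-oxabicyclo[4.1.0]hept-3-en-2-one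
Conditions: NaBH4 (1.0 equiv), CeCl3·7H2O (1.0 equiv), MeOH, −78 °C
Reagents that add atoms: none
Why: Luche reduction gives 1,2-addition only, and hydride attacks the C5 carbonyl (C2=O is shielded on its open face by the farnesyl CH2 on quaternary C1) from the face anti to the oxirane oxygen, setting C5 as R with the hydroxyl cis to the epoxide while the acetate survives at −78 °C.

**Compound list**

1 | 1,4-dibromo-2,5-dimethoxybenzene | COc1cc(Br)c(OC)cc1Br | starting material
2 | (2E,6E)-farnesyl bromide | BrC/C=C(\C)CC/C=C(\C)CCC=C(C)C | starting material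
3 | (4-bromo-2,5-dimethoxyphenyl)lithium | [Li]c1cc(OC)c(Br)cc1OC | intermediate
4 | 1-bromo-4-[(2E,6E)-farnesyl]-2,5-dimethoxybenzene | COc1cc(C/C=C(\C)CC/C=C(\C)CCC=C(C)C)c(OC)cc1Br | intermediate
5 | {4-[(2E,6E)-farnesyl]-2,5-dimethoxyphenyl}lithium | [Li]c1cc(OC)c(C/C=C(\C)CC/C=C(\C)CCC=C(C)C)cc1OC | intermediate
6 | lithium {4-[(2E,6E)-farnesyl]-2,5-dimethoxyphenyl}methoxide | [Li]OCc1cc(OC)c(C/C=C(\C)CC/C=C(\C)CCC=C(C)C)cc1OC | intermediate
7 | tert-butyl({4-[(2E,6E)-farnesyl]-2,5-dimethoxyphenyl}methoxy)diphenylsilane | CC(C)(C)[Si](OCc1cc(OC)c(C/C=C(\C)CC/C=C(\C)CCC=C(C)C)cc1OC)(c1ccccc1)c1ccccc1 | intermediate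
8 | 2-{[(tert-butyldiphenylsilyl)oxy]methyl}-5-[(2E,6E)-farnesyl]cyclohexa-2,5-diene-1,4-dione | CC(C)(C)[Si](OCC1=CC(=O)C(C/C=C(\C)CC/C=C(\C)CCC=C(C)C)=CC1=O)(c1ccccc1)c1ccccc1 | intermediate
9 | (1R,6S)-4-{[(tert-butyldiphenylsilyl)oxy]methyl}-1-[(2E,6E)-farnesyl]-7-oxabicyclo[4.1.0]hept-3-ene-2,5-dione | CC(C)(C)[Si](OCC1=CC(=O)[C@]2(C/C=C(\C)CC/C=C(\C)CCC=C(C)C)O[C@@H]2C1=O)(c1ccccc1)c1ccccc1 | intermediate
10 | (1R,6S)-1-[(2E,6E)-farnesyl]-4-(hydroxymethyl)-7-oxabicyclo[4.1.0]hept-3-ene-2,5-dione | OCC1=CC(=O)[C@]2(C/C=C(\C)CC/C=C(\C)CCC=C(C)C)O[C@@H]2C1=O | intermediate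
11 | (1R,6S)-4-(acetoxymethyl)-1-[(2E,6E)-farnesyl]-7-oxabicyclo[4.1.0]hept-3-ene-2,5-dione | CC(=O)OCC1=CC(=O)[C@]2(C/C=C(\C)CC/C=C(\C)CCC=C(C)C)O[C@@H]2C1=O | intermediate
12 | (1R,6S)-4-(acetoxymethyl)-1-[(2E,6E,10E)-12-hydroxy-3,7,11-trimethyldodeca-2,6,10-trien-1-yl]-7-oxabicyclo[4.1.0]hept-3-ene-2,5-dione | CC(=O)OCC1=CC(=O)[C@]2(C/C=C(\C)CC/C=C(\C)CC/C=C(\C)CO)O[C@@H]2C1=O | intermediate
13 | (1R,5R,6R)-4-(acetoxymethyl)-5-hydroxy-1-[(2E,6E,10E)-12-hydroxy-3,7,11-trimethyldodeca-2,6,10-trien-1-yl]-7-oxabicyclo[4.1.0]hept-3-en-2-one (hydroxyl cis to the oxirane oxygen) | CC(=O)OCC1=CC(=O)[C@]2(C/C=C(\C)CC/C=C(\C)CC/C=C(\C)CO)O[C@@H]2[C@@H]1O | target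

**Totals**

Total step count: 7. Longest linear sequence: 7 steps (from 1).

**Steps most likely to fail**

Step 4 (regio- and enantioselective epoxidation of the free quinone). The two quinone double bonds differ only in their CH2 substituent, so the wrong oxirane, the bis-epoxide, base-induced chromenol formation from the prenylquinone, or a modest ee are all possible. If the ee is only moderate, 9 must be enriched (preparative chiral HPLC or crystallisation of a derivative) to deliver the single enantiomer. The fallback sets out from 8 and comes back at 10. Quinone 8 is reduced with Na2S2O4 (EtOAc/H2O) to the hydroquinone silyl ether F1. This is desilylated with Et3N·3HF to 2-farnesyl-5-(hydroxymethyl)hydroquinone F2. The benzylic hydroxyl and the neighbouring phenol are tied together with 2,2-dimethoxypropane/PPTS as the benzodioxin acetonide F3, leaving only the phenol next to the farnesyl group free. Oxidation with PhI(OAc)2 in MeOH dearomatises it to the mixed quinone monoketal F4, in which only the farnesyl-bearing enone has an unsubstituted β-carbon, so the regiochemistry is fixed by the substrate. Epoxidation with t-BuOOH, aq NaOH and one of the same two cinchona salts (chosen for the oxirane configuration of 9) gives the epoxy ketal F5; its ketal carbon is an epimeric mixture that is erased in the next operation. Hydrolysis with aqueous CF3CO2H removes the acetonide and the ketal together and delivers 10, which is acetylated as in step 5.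

Step 6 (SeO2 ω-hydroxylation). Conversion must be kept low, the internal olefins can compete, and over-oxidation gives the ω-enal; any such enal is not lost, since step 7 reduces it back to the same allylic alcohol. The fallback sets out from 11 and comes back at 13. Cross-metathesis of 11 with methacrolein (second-generation Hoveyda–Grubbs catalyst, RuCl2(H2IMes)(=CH-C6H4-2-OiPr), CH2Cl2, 40 °C) exchanges the terminal isopropylidene for the (E)-enal and gives the ω-oxo epoxyquinone F6. The Luche conditions of step 7 with a second equivalent of hydride then reduce the aldehyde and the C5 ketone together to 13.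

Step 7 (regio- and diastereoselective mono-reduction in the presence of the acetate). Risks are reduction at C2, over-reduction to the diol, the trans epimer and acetate loss.

**Further compounds**

F1 | step 4 | 2-{[(tert-butyldiphenylsilyl)oxy]methyl}-5-[(2E,6E)-farnesyl]benzene-1,4-diol | CC(C)(C)[Si](OCc1cc(O)c(C/C=C(\C)CC/C=C(\C)CCC=C(C)C)cc1O)(c1ccccc1)c1ccccc1
F2 | step 4 | 2-[(2E,6E)-farnesyl]-5-(hydroxymethyl)benzene-1,4-diol | OCc1cc(O)c(C/C=C(\C)CC/C=C(\C)CCC=C(C)C)cc1O
F3 | step 4 | 7-[(2E,6E)-farnesyl]-2,2-dimethyl-4H-1,3-benzodioxin-6-ol | CC1(C)OCc2cc(O)c(C/C=C(\C)CC/C=C(\C)CCC=C(C)C)cc2O1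
F4 | step 4 | 7-[(2E,6E)-farnesyl]-8a-methoxy-2,2-dimethyl-4H-1,3-benzodioxin-6(8aH)-one (racemic at the ketal carbon) | COC12OC(C)(C)OCC1=CC(=O)C(C/C=C(\C)CC/C=C(\C)CCC=C(C)C)=C2
F5 | step 4 | 7,8-epoxide of F4 with the oxirane configured as in 9 (ketal carbon epimeric) | CC1(C)OCC2=CC(=O)[C@]3(C/C=C(\C)CC/C=C(\C)CCC=C(C)C)O[C@@H]3C2(OC)O1
F6 | step 6 | (1R,6S)-4-(acetoxymethyl)-1-[(2E,6E,10E)-3,7,11-trimethyl-12-oxododeca-2,6,10-trien-1-yl]-7-oxabicyclo[4.1.0]hept-3-ene-2,5-dione | CC(=O)OCC1=CC(=O)[C@]2(C/C=C(\C)CC/C=C(\C)CC/C=C(\C)C=O)O[C@@H]2C1=O
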